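Locants follow the target throughout: cyclohexanone C1 (C=O), C2 (propenyl), C3, C4 (bears C5'), C5 (hexenoyl), C6; tetronic acid O1', C2' (lactone C=O), C3', C4' (enol carbon), C5' (quaternary). Compounds are numbered 1–27 in the order in which they appear in the steps.

Remark on the chemistry: β-keto ester 8 is drawn as its trans keto tautomer; the carbon between its two carbonyl groups is configurationally labile, is fixed in step 4 and becomes the radical centre in step 6.

## Analysis of the target

The target 27 is a cyclohexanone that carries an (E)-prop-1-enyl group at C2, the quaternary carbon C5' of a 4-hydroxy-3,5-dimethylfuran-2(5H)-one (a 3-methyltetronic acid) at C4, and an (E)-hex-4-enoyl group at C5. It has four stereocentres, C2 (S), C4 (S), C5 (R) and C5' (R). The three ring substituents lie on one face, so C2 and C4 can both be equatorial while the acyl group at C5 is axial and cis to the bulky C4 substituent. C2 sits between the ketone and an alkene: it epimerises easily (towards the arrangement that is wanted), and the β,γ-double bond can slip into conjugation under base or strong acid. C5 is α to the side-chain ketone, the tetronic acid is a vinylogous carboxylic acid, and the two E-alkenes exclude hydrogenation. The hard parts are the C4–C5' bond, which joins a tertiary ring carbon to a fully substituted carbinol carbon with a fixed relative configuration, the cis relation of C4 and C5, and the ordering of three carbonyl groups of similar reactivity. The route rests on the 1,4-relation between C1 and the acyl carbonyl on C5 through C6. This dissonant pattern is what results when a methylene radical is inserted between the ketone and the α-carbon of a β-keto ester, so C6 can be the inserted carbon and the six-membered ring can come from a five-membered one. A second useful feature is that C5', with its oxygen, its methyl group and the carbon that becomes C4', is lactic acid in masked form.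

## Retrosynthetic reasoning

27 from 26. The C1 ketone is carried as a dioxolane and released last by mild aqueous acid. Every reagent used late in the route to build the tetronic acid and the side-chain ketone is a strong base or a carbon nucleophile, which a free β,γ-unsaturated ketone would not survive.

26 from 22 and 25. The bond between the acyl carbon on C5 and the chain is cut, giving the N-methoxy-N-methylamide 22 and the Grignard reagent 25, which comes from bromide 24 and alcohol 23. This bond is made late because, once the ketone exists, C5 can epimerise and a ketone enolate would compete in the ester condensation that closes the tetronic acid. The tetronic acid needs no protecting group, since its magnesium salt is inert to the Grignard reagent.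

22 from 21. The tetronic acid is cut at C3'–C4', a Dieckmann disconnection. That leaves a propionate ester on O1' and a methyl ester on C5', with no ketone in the molecule at the time of the condensation.

21 from 19. Both the amide on C5 and the free O1' come from opening a γ-lactone that joins the C5 carboxyl to O1'. The lactone does two jobs. It tells the two carboxyl carbons apart, one being a lactone carbonyl and the other a hindered methyl ester. It also holds C5 cis to C4 while the ring is elaborated.

19 back to 14. The ketal comes from ketone 18. The C2–H bond comes from conjugate reduction of dienone 17, with hydride going to C3 and a proton to C2 on the convex face. The C2–propenyl bond comes from cross-coupling of iodoenone 15 with boronic acid 16, and the iodide from enone 14. The C2=C3 double bond of 14 is what distinguishes C2 from C6; a saturated ketone would offer no such handle.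

14 from 13. The lactone arises when the dioxolanone of 13 is opened in acidic methanol: the freed tertiary hydroxyl closes onto the cis ester at C5.

13 from 12 (key disconnection). C6–C1 is cut and C5 is rejoined to C1, which leads back to the bromomethyl cyclopentenone β-keto ester 12. The reason for going through a five-membered ring is that its alkylidene β-keto ester is a far better Michael acceptor than any cyclohexenone that would have to accept the C5' nucleophile at C4. The radical ring enlargement then corrects the skeleton, places ketone and ester in the 1,4-relation, and sets C5.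

12 from 10 from 8. The enone comes from dehydrogenation of ketone 10, and the bromomethyl group from C-alkylation of β-keto ester 8. The alkylation also blocks enolisation towards the ester, so the dehydrogenation can only go to the side that becomes C2=C3.

8 from 6 and 3. The C4–C5' bond is cut as a Michael addition of the enolate 7 of dioxolanone 6 to the cyclopentenone ester 3. Compound 6 comes from 4 and 5, and it carries C5' with its oxygen and its carboxyl carbon at the right oxidation level. Compound 3 comes from 1.

## Alternatives that were turned down

Alternative 1: The C5–carbonyl and C4–C5' bonds are cut together as a [2+2] cycloaddition between cyclohexa-1,3-diene A2 and a chiral keteniminium ion whose ketene carbon carries the methyl and a silyloxymethyl group. The forward key step would give the cis-fused cyclobutanone A1, and a Baeyer–Villiger oxidation would then insert O1' next to the quaternary carbon, giving a lactone of the same kind as 14.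
- For it: two skeletal bonds and two adjacent stereocentres form in one step, and the cis ring fusion is enforced by the four-membered ring. On this point it is stronger than the chosen route, where the cis relation depends on an intermolecular hydrogen-atom transfer.
- Against it: the configuration at C5' depends on the keteniminium ion distinguishing a methyl from a CH2O group of similar size, and on the regiochemistry across the diene. The ring ketone is absent and must be brought in by allylic oxidation. C4' arrives as CH2O and needs two oxidations before any tetronic acid can be closed.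
- Comparison: the chosen route takes C5' from lactic acid with its carboxyl carbon already in place, and the C1 ketone is a product of the key step itself. It accepts a less secure C4/C5 relation in exchange.

Alternative 2: Only the C5–carbonyl bond is cut. The acyl carbon is delivered from O1' as an alkoxycarbonyl radical, generated from the Se-phenyl selenocarbonate A4, which adds 5-exo to C5 of an enone to give the cis-fused keto lactone A3 with the propenyl group already at C2.
- For it: the tether guarantees the cis relation of C4 and C5, the conditions are mild, and the product is a lactone of the type used in the chosen route with C2 already set. Its control of C5 is more secure than that of the chosen key step, and the fallback to step 6 below borrows exactly this tethering idea.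
- Against it: a tertiary alkoxycarbonyl radical can lose CO2 in competition with ring closure. A4 must already contain the C4–C5' stereopair, so the hardest bond of the target is left to another, unspecified construction. C2 of A4 is α to an enone carbonyl and epimerisable. C4' again arrives at the alcohol oxidation level.
- Comparison: the chosen route builds the C4–C5' bond within the same plan, by a Michael addition that the five-membered acceptor makes easy.

Alternative 3: The C4–C5 ring bond is cut. A nitrile-stabilised carbanion in the acyclic epoxynitrile A6 opens an epoxide, made by asymmetric epoxidation, at its secondary carbon with inversion, closing the ring to the hydroxy nitrile A5.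
- For it: C4 and C5' both come from one reagent-controlled epoxidation, and the inversion at C4 is certain. On absolute control at C4 it is stronger than the chosen route, where that centre depends on substrate-controlled facial selectivity in the Michael step.
- Against it: the carbon attacked is next to a fully substituted epoxide carbon, so the closure is slow and the seven-membered mode at the tertiary carbon competes. The nitrile centre C5 forms under equilibrating conditions, with no element that enforces the cis relation. The acyclic precursor is long and carries C2 and an E-alkene beside a ketal, which needs its own asymmetric step. The nitrile must later accept the pentenyl nucleophile beside a free tertiary alkoxide, and C4' again needs oxidation.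
- Comparison: the chosen route is shorter and makes ring, ketone and C5 in one operation, at the price of the radical step's risk.

Key step: step 6

## Route

Step 1
Reactants: 1 methyl 2-oxocyclopentane-1-carboxylate
Product: 3 methyl 5-oxocyclopent-1-ene-1-carboxylate, via selenide 2 (not isolated)
Conditions: PhSeCl, pyridine, CH2Cl2, 0 °C; then 30% H2O2, 0 °C to rt; used at once
Reagents that add atoms: none
Why: α-Selenenylation of the β-keto ester followed by oxidation and syn selenoxide elimination, which can only remove a ring hydrogen; the alkylidene β-keto ester dimerises on standing and is therefore taken straight into step 3.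

Step 2
Reactants: 4 (S)-lactic acid; 5 pivalaldehyde
Product: 6 (2S,5S)-2-tert-butyl-5-methyl-1,3-dioxolan-4-one
Conditions: TsOH (cat.), H2SO4 (cat.), pentane, reflux with water separator; crystallisation at −78 °C
Reagents that add atoms: none
Why: Acid-catalysed acetalisation under thermodynamic control should favour the 2,5-cis dioxolanone, which low-temperature crystallisation upgrades; the acetal centre stores the lactate configuration for the next step.

Step 3
Reactants: 6 (2S,5S)-2-tert-butyl-5-methyl-1,3-dioxolan-4-one; 3 methyl 5-oxocyclopent-1-ene-1-carboxylate
Product: 8 methyl (1R,2S)-2-[(2S,4R)-2-tert-butyl-4-methyl-5-oxo-1,3-dioxolan-4-yl]-5-oxocyclopentane-1-carboxylate, via lithium enolate 7 (not isolated)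
Conditions: LiN(iPr)2, THF, −78 °C; then 3 in THF, −78 °C; AcOH quench
Reagents that add atoms: none
Why: Michael addition to a doubly activated acceptor; the enolate is attacked on the face anti to the tert-butyl group, which sets C5' (self-regeneration of the lactate centre), and a lithium-bridged synclinal transition state that keeps the ring methylene of 3 away from the dioxolanone ring and places its hydrogen over it should set C4 as drawn; the stabilised β-keto ester enolate makes the addition irreversible.

Step 4
Reactants: 8 methyl (1R,2S)-2-[(2S,4R)-2-tert-butyl-4-methyl-5-oxo-1,3-dioxolan-4-yl]-5-oxocyclopentane-1-carboxylate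
Product: 10 methyl (1R,2S)-1-(bromomethyl)-2-[(2S,4R)-2-tert-butyl-4-methyl-5-oxo-1,3-dioxolan-4-yl]-5-oxocyclopentane-1-carboxylate, via sodium enolate 9 (not isolated)
Conditions: NaH, THF, 0 °C; then CH2Br2 (excess), HMPA, 60 °C
Reagents that add atoms: dibromomethane BrCBr
Why: C-Alkylation of a β-keto ester enolate with excess dibromomethane in a dipolar medium; the electrophile should enter trans to the bulky neighbour, but this centre becomes a radical in step 6, so its configuration does not matter.

Step 5
Reactants: 10 methyl (1R,2S)-1-(bromomethyl)-2-[(2S,4R)-2-tert-butyl-4-methyl-5-oxo-1,3-dioxolan-4-yl]-5-oxocyclopentane-1-carboxylate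
Product: 12 methyl (1R,5S)-1-(bromomethyl)-5-[(2S,4R)-2-tert-butyl-4-methyl-5-oxo-1,3-dioxolan-4-yl]-2-oxocyclopent-3-ene-1-carboxylate, via trimethylsilyl enol ether 11 (not isolated)
Conditions: TMSOTf, Et3N, CH2Cl2, 0 °C; then Pd(OAc)2 (10 mol %), O2 (1 atm), DMSO, 40 °C
Reagents that add atoms: none
Why: Saegusa–Ito dehydrogenation; the ketone has a single enolisable side, so soft enolisation gives one silyl enol ether, and divalent palladium (re-formed by O2) converts it into the enone; the neopentyl-type bromide is inert to displacement and to the zerovalent palladium that passes through the cycle.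

Step 6
Reactants: 12 methyl (1R,5S)-1-(bromomethyl)-5-[(2S,4R)-2-tert-butyl-4-methyl-5-oxo-1,3-dioxolan-4-yl]-2-oxocyclopent-3-ene-1-carboxylate
Product: 13 methyl (1R,2S)-2-[(2S,4R)-2-tert-butyl-4-methyl-5-oxo-1,3-dioxolan-4-yl]-5-oxocyclohex-3-ene-1-carboxylate
Conditions: Bu3SnH (1.3 equiv, syringe pump), AIBN (cat.), benzene, 80 °C, high dilution
Reagents that add atoms: none
Why: Dowd–Beckwith one-carbon ring expansion: the tin radical abstracts bromine, the primary radical closes 3-exo-trig onto the ketone carbon, and the cyclopropyloxy radical reopens by β-scission of the bond to the quaternary carbon, so that C6–C1 is made, C5–C1 is broken and the six-membered ring arises by enlargement and not by direct cyclisation. The direction of the β-scission is secured by the ester, which stabilises the ring-expanded tertiary radical at C5, and the enone double bond stays a spectator because no reasonable ring size leads to it. The closest known reaction type is the tin hydride ring expansion of α-bromomethyl cyclic β-keto esters, which includes ketones conjugated to an arene; the cross-conjugated enone is a further member of that class. The new stereocentre C5 is set when Bu3SnH transfers hydrogen: strain with the in-plane ester should turn the C4 substituent pseudo-axial, where it covers one face of the planar radical, so hydrogen arrives anti to it and the ester ends up cis to C4. Two selectivities are needed and pull in opposite directions: rearrangement must outrun direct reduction of the primary radical, which calls for a low stationary tin hydride concentration, and hydrogen transfer to the C5 radical must outrun loss of the captodative dioxolanonyl radical by cleavage of C4–C5', which calls for a concentration no lower than necessary.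

Step 7
Reactants: 13 methyl (1R,2S)-2-[(2S,4R)-2-tert-butyl-4-methyl-5-oxo-1,3-dioxolan-4-yl]-5-oxocyclohex-3-ene-1-carboxylate
Product: 14 methyl (1R,3aR,7aS)-1-methyl-3,5-dioxo-1,3,3a,4,5,7a-hexahydro-2-benzofuran-1-carboxylate (cis-fused enone lactone: lactone between the C5 carboxyl and O1', C2=C3 enone, CH3 and CO2CH3 on C5')
Conditions: HCl (1.25 M in MeOH), 50 °C
Reagents that add atoms: methanol CO
Why: Acid-catalysed methanolysis opens the dioxolanone to the C5' methyl ester and frees the tertiary hydroxyl, which closes onto the cis ester at C5 to give a cis-fused γ-lactone; the enone tolerates acid better than methoxide, and from here on the two carboxyl carbons are chemically different and C5 is held in a ring fusion.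

Step 8
Reactants: 14 cis-fused enone lactone
Product: 15 methyl (1R,3aR,7aR)-6-iodo-1-methyl-3,5-dioxo-1,3,3a,4,5,7a-hexahydro-2-benzofuran-1-carboxylate (14 with iodine on C2)
Conditions: I2, pyridine, CH2Cl2, 0 °C to rt
Reagents that add atoms: iodine II
Why: α-Iodination of an enone by conjugate addition of pyridine, iodination of the resulting enolate and elimination; only C2 can react, which fixes the site of the later carbon substituent.

Step 9
Reactants: 15 α-iodoenone lactone; 16 (E)-prop-1-enylboronic acid
Product: 17 methyl (1R,3aR,7aS)-1-methyl-3,5-dioxo-6-[(E)-prop-1-enyl]-1,3,3a,4,5,7a-hexahydro-2-benzofuran-1-carboxylate (dienone lactone)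
Conditions: PdCl2(PhCN)2 (5 mol %), Ph3As, Ag2O, THF/H2O (8:1), rt
Reagents that add atoms: none
Why: Suzuki–Miyaura coupling of an α-iodoenone with an alkenylboronic acid under Ag2O promotion at room temperature, with retention of the E geometry; no alkoxide or hydroxide base is present that could open the lactone.

Step 10
Reactants: 17 dienone lactone
Product: 18 methyl (1R,3aR,6S,7aS)-1-methyl-3,5-dioxo-6-[(E)-prop-1-enyl]octahydro-2-benzofuran-1-carboxylate (C2 propenyl cis to the C4–C5' bond)
Conditions: [(Ph3P)CuH]6 (0.5 equiv), H2O (5 equiv), benzene/THF, rt; aq. NH4Cl
Reagents that add atoms: none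
Why: Conjugate reduction by a copper hydride puts hydride on C3 only and leaves the alkenes, lactone and ester alone; the copper dienolate should be protonated at C2 (kinetic α-protonation) from the convex face of the cis-fused bicycle, which places the propenyl group cis to C4–C5', the arrangement that is also equatorial and thermodynamically preferred.

Step 11
Reactants: 18 propenyl ketone lactone
Product: 19 C1 ethylene ketal of 18 (spiro-1,3-dioxolane at C1; stereocentres as in 18)
Conditions: (TMSOCH2)2, TMSOTf (cat.), CH2Cl2, −78 to −20 °C; pyridine quench
Reagents that add atoms: 1,2-bis(trimethylsilyloxy)ethane C[Si](C)(C)OCCO[Si](C)(C)C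
Why: Aprotic ketalisation at low temperature avoids enolisation, so the β,γ-double bond and C2 should stay as they are; the ketal shields C1 from the basic and nucleophilic reagents of steps 12, 13 and 15.

Step 12
Reactants: 19 ketal lactone
Product: 21 Weinreb amide propionate (C1 ketal; C5 carries C(=O)N(OCH3)CH3; C5' carries CH3, CO2CH3 and O-propanoyl; C2, C4, C5, C5' as in 27), via chloromagnesium alkoxide 20 (not isolated)
Conditions: MeONHMe·HCl, iPrMgCl, THF, −20 to 0 °C; then EtCOCl, 0 °C to rt
Reagents that add atoms: N,O-dimethylhydroxylamine hydrochloride CNOC.Cl; propionyl chloride CCC(=O)Cl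
Why: Aminolysis of the γ-lactone by the magnesium amide gives the Weinreb amide and a tertiary magnesium alkoxide, the methyl ester on the fully substituted C5' being much less accessible; under basic conditions the alkoxide cannot displace the amide again, and it is O-acylated in the same flask before a protic work-up could allow relactonisation.

Step 13
Reactants: 21 Weinreb amide propionate
Product: 22 tetronic acid Weinreb amide (C1 ketal; C5 amide; 4-hydroxy-3,5-dimethylfuran-2(5H)-one joined through C5' to C4)
Conditions: LiN(SiMe3)2 (3 equiv), THF, −78 to 0 °C; cold 0.5 M HCl
Reagents that add atoms: none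
Why: Dieckmann condensation: the propionate enolate attacks the geminal methyl ester in a five-membered closure and the stable tetronate anion drives it; the amide α-hydrogen at C5 is tertiary, hindered and less acidic, so C5 should not be touched, and no ketone is present to compete.

Step 14
Reactants: 23 (E)-pent-3-en-1-ol
Product: 24 (E)-5-bromopent-2-ene
Conditions: CBr4, PPh3, CH2Cl2, 0 °C
Reagents that add atoms: carbon tetrabromide BrC(Br)(Br)Br
Why: Appel reaction of a primary alcohol under neutral conditions, which leaves the alkene geometry alone.

Step 15
Reactants: 22 tetronic acid Weinreb amide; 24 (E)-5-bromopent-2-ene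
Product: 26 C1 ethylene ketal of the target, via Grignard reagent 25 (not isolated)
Conditions: Mg, THF, rt (24 to 25); then 22, THF, 0 °C to rt (3.5 equiv of 25); cold 0.5 M HCl
Reagents that add atoms: none
Why: Weinreb ketone synthesis: the first equivalent of Grignard reagent turns the tetronic acid into its unreactive magnesium salt, further reagent adds to the amide to give a chelated tetrahedral intermediate that only collapses on work-up, so the ketone cannot be attacked twice; the ketal protects C1.

Step 16
Reactants: 26 C1 ethylene ketal of the target
Product: 27 (5R)-5-[(1S,2R,5S)-2-[(E)-hex-4-enoyl]-4-oxo-5-[(E)-prop-1-enyl]cyclohexyl]-4-hydroxy-3,5-dimethylfuran-2(5H)-one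
Conditions: 1 M HCl, THF, rt, short contact
Reagents that add atoms: water O
Why: Acid-catalysed hydrolysis of the dioxolane; the tetronic acid and both alkenes are stable to dilute acid, the C2 arrangement is the thermodynamic one, and short contact at room temperature should avoid enolisation at C5 and migration of the β,γ-double bond.

## Compound list

1 | methyl 2-oxocyclopentane-1-carboxylate | COC(=O)C1CCCC1=O | starting material
2 | methyl 2-oxo-1-(phenylselanyl)cyclopentane-1-carboxylate (racemic) | COC(=O)C1([Se]c2ccccc2)CCCC1=O | intermediate
3 | methyl 5-oxocyclopent-1-ene-1-carboxylate | COC(=O)C1=CCCC1=O | intermediate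
4 | (S)-lactic acid | C[C@H](O)C(=O)O | starting material
5 | pivalaldehyde | CC(C)(C)C=O | starting material
6 | (2S,5S)-2-tert-butyl-5-methyl-1,3-dioxolan-4-one | C[C@@H]1O[C@H](C(C)(C)C)OC1=O | intermediate
7 | lithium enolate of 6 | CC1=C([O-])O[C@@H](C(C)(C)C)O1.[Li+] | intermediate
8 | methyl (1R,2S)-2-[(2S,4R)-2-tert-butyl-4-methyl-5-oxo-1,3-dioxolan-4-yl]-5-oxocyclopentane-1-carboxylate | COC(=O)[C@H]1C(=O)CC[C@@H]1[C@@]2(C)O[C@H](C(C)(C)C)OC2=O | intermediate
9 | sodium enolate of 8 | COC(=O)C1=C([O-])CC[C@@H]1[C@@]2(C)O[C@H](C(C)(C)C)OC2=O.[Na+] | intermediate
10 | methyl (1R,2S)-1-(bromomethyl)-2-[(2S,4R)-2-tert-butyl-4-methyl-5-oxo-1,3-dioxolan-4-yl]-5-oxocyclopentane-1-carboxylate | COC(=O)[C@]1(CBr)C(=O)CC[C@@H]1[C@@]2(C)O[C@H](C(C)(C)C)OC2=O | intermediate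
11 | methyl (1R,5S)-1-(bromomethyl)-5-[(2S,4R)-2-tert-butyl-4-methyl-5-oxo-1,3-dioxolan-4-yl]-2-(trimethylsilyloxy)cyclopent-2-ene-1-carboxylate | COC(=O)[C@]1(CBr)C(O[Si](C)(C)C)=CC[C@@H]1[C@@]2(C)O[C@H](C(C)(C)C)OC2=O | intermediate
12 | methyl (1R,5S)-1-(bromomethyl)-5-[(2S,4R)-2-tert-butyl-4-methyl-5-oxo-1,3-dioxolan-4-yl]-2-oxocyclopent-3-ene-1-carboxylate | COC(=O)[C@]1(CBr)C(=O)C=C[C@@H]1[C@@]2(C)O[C@H](C(C)(C)C)OC2=O | intermediate
13 | methyl (1R,2S)-2-[(2S,4R)-2-tert-butyl-4-methyl-5-oxo-1,3-dioxolan-4-yl]-5-oxocyclohex-3-ene-1-carboxylate | COC(=O)[C@@H]1CC(=O)C=C[C@@H]1[C@@]2(C)O[C@H](C(C)(C)C)OC2=O | intermediate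
14 | methyl (1R,3aR,7aS)-1-methyl-3,5-dioxo-1,3,3a,4,5,7a-hexahydro-2-benzofuran-1-carboxylate | COC(=O)[C@]1(C)OC(=O)[C@@H]2CC(=O)C=C[C@H]12 | intermediate
15 | methyl (1R,3aR,7aR)-6-iodo-1-methyl-3,5-dioxo-1,3,3a,4,5,7a-hexahydro-2-benzofuran-1-carboxylate | COC(=O)[C@]1(C)OC(=O)[C@@H]2CC(=O)C(I)=C[C@H]12 | intermediate
16 | (E)-prop-1-enylboronic acid | C/C=C/B(O)O | starting material
17 | methyl (1R,3aR,7aS)-1-methyl-3,5-dioxo-6-[(E)-prop-1-enyl]-1,3,3a,4,5,7a-hexahydro-2-benzofuran-1-carboxylate | COC(=O)[C@]1(C)OC(=O)[C@@H]2CC(=O)C(/C=C/C)=C[C@H]12 | intermediate
18 | methyl (1R,3aR,6S,7aS)-1-methyl-3,5-dioxo-6-[(E)-prop-1-enyl]octahydro-2-benzofuran-1-carboxylate | COC(=O)[C@]1(C)OC(=O)[C@@H]2CC(=O)[C@H](/C=C/C)C[C@H]12 | intermediate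
19 | C1 ethylene ketal of 18 (spiro-1,3-dioxolane in place of the ring ketone; stereocentres as in 18) | COC(=O)[C@]1(C)OC(=O)[C@@H]2CC3(OCCO3)[C@H](/C=C/C)C[C@H]12 | intermediate
20 | chloromagnesium alkoxide of the ring-opened hydroxy Weinreb amide (C5 amide, O1' as magnesium alkoxide) | CON(C)C(=O)[C@@H]1CC2(OCCO2)[C@H](/C=C/C)C[C@@H]1[C@](C)(C(=O)OC)[O-].[Mg+2].[Cl-] | intermediate
21 | Weinreb amide propionate: C1 ketal, C5 C(=O)N(OCH3)CH3, C5' bearing CH3, CO2CH3 and O-propanoyl; C2, C4, C5, C5' as in 27 | CON(C)C(=O)[C@@H]1CC2(OCCO2)[C@H](/C=C/C)C[C@@H]1[C@](C)(C(=O)OC)OC(=O)CC | intermediate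
22 | tetronic acid Weinreb amide: C1 ketal, C5 C(=O)N(OCH3)CH3, 4-hydroxy-3,5-dimethylfuran-2(5H)-one at C4; configuration as in 27 | CON(C)C(=O)[C@@H]1CC2(OCCO2)[C@H](/C=C/C)C[C@@H]1[C@@]1(C)OC(=O)C(C)=C1O | intermediate
23 | (E)-pent-3-en-1-ol | C/C=C/CCO | starting material
24 | (E)-5-bromopent-2-ene | C/C=C/CCBr | intermediate
25 | (E)-pent-3-enylmagnesium bromide | C/C=C/CC[Mg]Br | intermediate
26 | C1 ethylene ketal of the target | C/C=C/CCC(=O)[C@@H]1CC2(OCCO2)[C@H](/C=C/C)C[C@@H]1[C@@]1(C)OC(=O)C(C)=C1O | intermediate
27 | (5R)-5-[(1S,2R,5S)-2-[(E)-hex-4-enoyl]-4-oxo-5-[(E)-prop-1-enyl]cyclohexyl]-4-hydroxy-3,5-dimethylfuran-2(5H)-one | C/C=C/CCC(=O)[C@@H]1CC(=O)[C@H](/C=C/C)C[C@@H]1[C@@]1(C)OC(=O)C(C)=C1O | target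

## Step count and least certain steps

Total: 16 steps. Longest linear sequence: 14 steps (from 1 through steps 1, 3–13, 15 and 16; the same length from 4 through step 2).

Step 6 (key step). Three things can go wrong:
- Premature reduction: the primary radical may take hydrogen before it rearranges, because addition to a conjugated ketone gives up the enone conjugation and may be slow.
- Fragmentation: the ring-expanded C5 radical may shed the captodative dioxolanonyl radical by cleaving C4–C5'. The C4 substituent that shields one face is also aligned with the radical orbital, and high dilution slows the competing hydrogen transfer.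
- Poor facial selectivity: hydrogen transfer is intermolecular and guided only by sterics.

The fallback keeps the ring expansion but ties the oxygen in first. It sets out from 8 and returns at 14. Acidic methanol, as in step 7, converts 8 into the cis-fused keto lactone F1, in which O1' is already joined to the ring carboxyl. Alkylation of its sodium enolate with dibromomethane gives the angular bromomethyl keto lactone F2, soft enolisation its trimethylsilyl enol ether F3, and Saegusa–Ito oxidation the bromomethyl enone lactone F4. Tin hydride ring expansion of F4 gives 14 directly. In F4 the ring-expanded radical sits at a ring-fusion carbon, so hydrogen transfer can only give the cis-fused lactone. The C4–C5' bond then lies close to the nodal plane of the radical, which should shut down the fragmentation.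

Step 3. The likely failure is poor or reversed facial selectivity on the acceptor, which gives the wrong relative configuration between C4 and C5'. The attack anti to the tert-butyl group is dependable, but the orientation of the cyclopentenone in the lithium-bridged transition state rests on a model. The fallback sets out from 6 and returns at 8. Compound 6 is converted with LiN(iPr)2 and Me3SiCl into the silyl ketene acetal F5. F5 adds to 3 under catalytic TMSOTf at −78 °C in a Mukaiyama–Michael reaction, through an open transition state with no lithium bridge, and aqueous work-up gives 8. The enolate face is unchanged, but the acceptor is oriented by different contacts.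

Step 4. The hindered enolate may be alkylated on oxygen, or not at all, by the poor electrophile dibromomethane. The fallback sets out from 8 and returns at 13. Aldol reaction with aqueous formaldehyde and KHCO3 gives the hydroxymethyl keto ester F6. PPh3, I2 and imidazole convert it into the iodomethyl keto ester F7, which must be prepared promptly because F6 can undergo retro-aldol cleavage. Enol silylation gives the silyl enol ether F8, Saegusa–Ito oxidation gives the iodomethyl cyclopentenone F9, and the same tin hydride ring expansion of F9 gives 13.

Step 10. The copper dienolate may be protonated at the chain terminus, which moves the double bond into conjugation, or on the wrong face at C2. The fallback sets out from 14 and returns at 18, and introduces the side chain at a stage where it cannot conjugate. K[sBu3BH] at −78 °C reduces the enone of 14 in the conjugate sense, and the regiodefined enolate is alkylated with allyl bromide to give the allyl ketone F10. C2 of F10 can be equilibrated with a mild amine base to the arrangement cis to C4–C5'. RuHCl(CO)(PPh3)3 in warm toluene then moves the terminal alkene by one position to the (E)-propenyl group of 18.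

Step 12. The tertiary alkoxide may return to the lactone once the excess amide is consumed, the amide may attack the C5' ester, or acylation of the hindered alkoxide may be incomplete. The fallback avoids a free tertiary hydroxyl next to a carboxyl-level C5 carbon by carrying C5 at the alcohol level. It sets out from 19 and returns at 26. iBu2AlH at −78 °C reduces the lactone to the lactol F11. Grignard reagent 25 opens F11 to the diol F12, a mixture at the new carbinol that is removed later by oxidation. Et3SiCl and imidazole silylate the secondary hydroxyl to give the silyl ether F13, and propionic anhydride with DMAP acylates the tertiary hydroxyl to give the propionate F14. LiN(SiMe3)2 closes the tetronic acid to the silyl ether tetronic acid F15. HF·pyridine frees the secondary alcohol F16, and Dess–Martin oxidation gives 26.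

## Further compounds

F1 | step 6 | cis-fused keto lactone, methyl 1-methyl-3,4-dioxohexahydro-1H-cyclopenta[c]furan-1-carboxylate type (lactone between ring carboxyl and O1' on the cyclopentanone) | COC(=O)[C@]1(C)OC(=O)[C@@H]2C(=O)CC[C@H]12
F2 | step 6 | angular bromomethyl keto lactone (F1 with CH2Br on the ring-fusion carbon between the two carbonyl groups) | COC(=O)[C@]1(C)OC(=O)[C@]2(CBr)C(=O)CC[C@H]12
F3 | step 6 | trimethylsilyl enol ether of F2 | COC(=O)[C@]1(C)OC(=O)[C@]2(CBr)C(O[Si](C)(C)C)=CC[C@H]12
F4 | step 6 | bromomethyl enone lactone (cyclopentenone analogue of F2) | COC(=O)[C@]1(C)OC(=O)[C@]2(CBr)C(=O)C=C[C@H]12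
F5 | step 3 | (2S)-2-tert-butyl-5-methyl-4-(trimethylsilyloxy)-1,3-dioxole | CC1=C(O[Si](C)(C)C)O[C@@H](C(C)(C)C)O1
F6 | step 4 | hydroxymethyl keto ester (10 with CH2OH in place of CH2Br) | COC(=O)[C@]1(CO)C(=O)CC[C@@H]1[C@@]2(C)O[C@H](C(C)(C)C)OC2=O
F7 | step 4 | iodomethyl keto ester (10 with CH2I in place of CH2Br) | COC(=O)[C@]1(CI)C(=O)CC[C@@H]1[C@@]2(C)O[C@H](C(C)(C)C)OC2=O
F8 | step 4 | trimethylsilyl enol ether of F7 | COC(=O)[C@]1(CI)C(O[Si](C)(C)C)=CC[C@@H]1[C@@]2(C)O[C@H](C(C)(C)C)OC2=O
F9 | step 4 | iodomethyl cyclopentenone (12 with CH2I in place of CH2Br) | COC(=O)[C@]1(CI)C(=O)C=C[C@@H]1[C@@]2(C)O[C@H](C(C)(C)C)OC2=O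
F10 | step 10 | allyl ketone lactone (18 with prop-2-enyl in place of (E)-prop-1-enyl at C2) | COC(=O)[C@]1(C)OC(=O)[C@@H]2CC(=O)[C@H](CC=C)C[C@H]12
F11 | step 12 | lactol of 19 (lactone carbonyl reduced to CH(OH); anomeric mixture) | COC(=O)[C@]1(C)OC(O)[C@@H]2CC3(OCCO3)[C@H](/C=C/C)C[C@H]12
F12 | step 12 | diol: C1 ketal, C5 bearing CH(OH)-(E)-pent-3-enyl (carbinol mixture), C5' bearing OH, CH3 and CO2CH3 | C/C=C/CCC(O)[C@@H]1CC2(OCCO2)[C@H](/C=C/C)C[C@@H]1[C@@](C)(O)C(=O)OC
F13 | step 12 | triethylsilyl ether of the secondary hydroxyl of F12 | C/C=C/CCC(O[Si](CC)(CC)CC)[C@@H]1CC2(OCCO2)[C@H](/C=C/C)C[C@@H]1[C@@](C)(O)C(=O)OC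
F14 | step 12 | O1' propionate of F13 | C/C=C/CCC(O[Si](CC)(CC)CC)[C@@H]1CC2(OCCO2)[C@H](/C=C/C)C[C@@H]1[C@@](C)(OC(=O)CC)C(=O)OC
F15 | step 12 | silyl ether tetronic acid (26 with CH(OSiEt3) in place of the side-chain C=O) | C/C=C/CCC(O[Si](CC)(CC)CC)[C@@H]1CC2(OCCO2)[C@H](/C=C/C)C[C@@H]1[C@@]1(C)OC(=O)C(C)=C1O
F16 | step 12 | secondary alcohol tetronic acid (26 with CH(OH) in place of the side-chain C=O) | C/C=C/CCC(O)[C@@H]1CC2(OCCO2)[C@H](/C=C/C)C[C@@H]1[C@@]1(C)OC(=O)C(C)=C1O
A1 | alternative 1 | cis-fused 8-methyl-8-[(triisopropylsilyloxy)methyl]bicyclo[4.2.0]oct-2-en-7-one | O=C2[C@@H]1CCC=C[C@@H]1[C@@]2(CO[Si](C(C)C)(C(C)C)C(C)C)C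
A2 | alternative 1 | cyclohexa-1,3-diene | C1=CC=CCC1
A3 | alternative 2 | cis-fused keto lactone carrying the propenyl group and a tert-butyldimethylsilyloxymethyl group | O=C2[C@@H]1CC(=O)[C@H](/C=C/C)C[C@@H]1[C@@](CO[Si](C)(C)C(C)(C)C)(C)O2
A4 | alternative 2 | Se-phenyl selenocarbonate of the tertiary alcohol on the 6-propenyl-4-substituted cyclohex-2-enone | O=C1C=C[C@H](C[C@H]1/C=C/C)[C@](C)(CO[Si](C)(C)C(C)(C)C)OC(=O)[Se]c1ccccc1
A5 | alternative 3 | cyclised hydroxy nitrile with cis C4 and C5 substituents | N#C[C@@H]1CC3(OCCO3)[C@H](/C=C/C)C[C@@H]1[C@@](CO[Si](C)(C)C(C)(C)C)(C)O
A6 | alternative 3 | acyclic epoxynitrile (ketal, propenyl stereocentre and trisubstituted epoxide) | N#CCCC1(OCCO1)[C@H](/C=C/C)C[C@@H]2O[C@@]2(C)CO[Si](C)(C)C(C)(C)C
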